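(Readings and results were computed with constants of no real substance.)

A stirred tank invites a pitfall: its mean residence time gets taken for a reaction time, and the outlet is read off the batch curve at that hour.

| flask | substrate | catalyst | remark | time |
|---|---|---|---|---|
| elm | 0.40 M | 0.44 mM | run made earlier |  |
| birch | 0.20 M | 0.44 mM | run made earlier |  |
| maple | 0.80 M | 0.44 mM | run made earlier |  |
| cedar | 0.40 M | 0.88 mM | run made earlier |  |
| epsilon | 0.40 M | 0.44 mM | one stirred flow tank at steady state, fed with the mixture as stated, mean residence time 200 h |  |
| gamma | 0.40 M | 0.44 mM | a single well-mixed tank run continuously and read at steady state, 20 h in it on average |  |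
| theta | 0.40 M | 0.44 mM | plug flow through a tube for 20 h, no back-mixing | 20 h |
| delta | 0.40 M | 0.44 mM | a closed flask charged with all of it at once and left for 20 h | 20 h |

1. the set-up with the highest amount of target at the outlet or at the end, in percent of the substrate put in ("none" if the first two lie within 2 percentage points) (epsilon / gamma / theta / delta / none)
2. amount of target at the outlet or at the end, in percent of the substrate put in, epsilon
3. amount of target at the outlet or at the end, in percent of the substrate put in, gamma
4. amount of target at the outlet or at the end, in percent of the substrate put in, theta
5. amount of target at the outlet or at the end, in percent of the substrate put in, delta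

- the stated concentrations are those of everything mixed, before any reaction; amounts are the same in each set-up
- candidate steps: substrate <-> target; substrate + catalyst <-> isomer of the product A + catalyst; substrate + catalyst <-> isomer of the product B + catalyst
- the earlier runs were made in a closed, stirred flask

At 8.00 h the closed flasks charged with 0.20 M, 0.40 M and 0.80 M of substrate gave 32.4 %, 32.4 % and 32.2 % of target. The percentage does not follow the charge, so we treat the steps as pseudo-first-order at fixed catalyst and the curve as a sum of exponentials. The four set-ups carry the substrate and catalyst charge of elm, so of the runs below we read elm: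

| run | time / h | target / % |
|---|---|---|
| elm | 1.33 | 8.9 |
| elm | 4.00 | 20.8 |
| elm | 8.00 | 32.4 |
| elm | 10.0 | 35.4 |
| elm | 15.0 | 42.3 |
| elm | 20.0 | 48.1 |
| birch | 1.50 | 10.4 |
| birch | 5.00 | 25.9 |
| birch | 8.00 | 32.4 |
| birch | 12.0 | 38.8 |
| birch | 20.0 | 47.4 |
| birch | 25.0 | 51.7 |
| maple | 2.00 | 13.2 |
| maple | 3.00 | 17.1 |
| maple | 5.00 | 24.9 |
| maple | 8.00 | 32.2 |
| maple | 15.0 | 41.6 |
| maple | 25.0 | 51.1 |
| cedar | 2.00 | 12.1 |
| cedar | 4.00 | 18.5 |
| cedar | 6.00 | 23.9 |
| cedar | 12.0 | 33.4 |
| cedar | 25.0 | 49.7 |

(scatter of a reading: 0.5 percentage points)

Take the last three rows of elm, which are equally spaced. Target gains 6.9 percentage points and then 5.8 points. If each later gain keeps that ratio, the gains sum to a level we call the end level, the target the curve is heading for: 78.7 %. This is a soft reading, since the two gains differ by 1.1 points and each reading scatters by 0.5 points. The same ratio gives a slow rate of 0.0347 h⁻¹. Projected back to the start, the slow term spans 61 points of the end level. The remaining 17 points belong to a fast term, and the first row of elm puts its rate at 0.326 h⁻¹.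

Theta and delta give every portion the same age, so we read them at the last row of elm, 48.1 %. In a tank, ages spread, and each exponential term is replaced by one over one plus rate times residence time. That gives 40.2 % for gamma and 70.7 % for epsilon. In epsilon, by the spread of ages in a stirred tank, 88.2 % of the outflow has stayed longer than the latest reading of 25.0 h, more than the younger share, so our epsilon figure rests on the end level.

The forecast gives epsilon as best, with 63 % in epsilon, 39.3 % in gamma and 47.8 % in theta and delta, "because the long residence time approaches equilibrium"; our epsilon figure is higher, at 70.7 %.

The simulation gives 69.9 % in epsilon, 39.8 % in gamma, and 47.3 % in theta and 47.3 % in delta, so epsilon is best.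

    substrate ⇌ target (K = 10.2, k = 0.0801 h⁻¹)
    substrate + catalyst ⇌ isomer of the product A + catalyst, rate k2*[substrate]*[catalyst] forward; the back reaction follows from the equilibrium constant (K = 1.10, k = 168 M⁻¹ h⁻¹)
    substrate + catalyst ⇌ isomer of the product B + catalyst, rate k3*[substrate]*[catalyst] forward; the back reaction follows from the equilibrium constant (K = 0.696, k = 158 M⁻¹ h⁻¹)

The epsilon outlet still holds 11.2 % of substrate and 7.43 % of isomer of the product B. It stands 8.8 points below the end level, where our slow term allowed 7.7 points. Carried to the tube of theta read at 3.0 d, the end level less the decayed slow term gives 73.7 %, and that flask holds 71.5 % of target.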